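## Structural features

The target is a 2,3-dihydro-1-benzofuran: benzene ring A is fused to the five-membered oxygen ring B (O1, C2, C3, C3a, C7a). C5 of ring A, para to O1, carries an (E)-propenoic acid. C2 of ring B carries the chain C1'H(CH3)–CH2–O, whose oxygen is acylated by (E)-4-hydroxycinnamic acid. The two stereocenters, C2 (S) and C1' (S), are directly bonded; in the zigzag CH2O–C1'–C2–C3 the methyl group on C1' and O1 on C2 lie on the same side (syn). The fragile groups are the two cinnamate-type acceptors, the free phenol, and a free carboxylic acid beside a cleavable alkyl ester, so hydroxide, hydride and hard nucleophiles are excluded late in the route. The real difficulty is absolute control at C2, relay of that control to C1', and an end game that leaves one free acid and one ester without protecting-group traffic. The key step exploits the fact that C2 is bonded to the benzylic carbon C3 (attached to C3a of ring A), to O1 and to C1'. A boron-bearing C2 can therefore receive the C3a–C3 and C2–C1' bonds in one three-component coupling, and its C–B bond then becomes the C2–O bond. That oxygen closes ring B at C7a by displacing a fluoride activated by the para carbonyl group at C5.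

## Logic of the disconnections

**16 to 14 and 15.** The C=C bond of the propenoic acid on C5 is cut. This acid is the only function that would otherwise need protection beside the side-chain ester; a condensation with decarboxylation releases it directly as the free (E)-acid in the last step. The gain is the removal of the conjugated acid and of every protecting group. The demand is that the condensation leaves the alkyl ester and the free phenol of 14 alone, so the amine is catalytic and no hydroxide is used.

**14 to 12 and 13.** The O–CH2 bond of the side-chain ester is cut (the alkyl C–O bond, not the acyl C–O bond). Forming this bond by displacement lets 13 be used unprotected, because its carboxyl group is far more acidic than its phenol. The gain is a convergent union of the chiral core with a commercial acid. The demand is chemoselectivity between carboxylate and phenoxide, substitution at a β-branched primary carbon, and a core in which the side-chain hydroxyl is the only free alcohol, so C5 must already stand at the aldehyde level.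

**12 to 11 to 10.** No skeletal bond is cut; the formyl group on C5 is traced back through the benzylic alcohol to a methyl ester. The ester is needed earlier as the para activator for ring closure and must be inert toward the allylboronate 6, which an aldehyde would not be. The gain is a robust spectator at C5 through the boron chemistry. The demand is an oxidant that distinguishes the benzylic from the aliphatic primary alcohol of 11.

**10 to 8.** The C–O bond of the CH2OH group and the C1'–H bond are cut, which leads back to a 1,1-disubstituted alkene. C1' sits next to C2, so a face-selective hydrometalation controlled by C2 can set it. The gain is the loss of one stereocenter and one oxygen. The demand is anti-Markovnikov regiochemistry and syn selectivity, which calls for the rhodium-catalysed variant.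

**8 to 7.** The O1–C7a bond is cut. An aryl ether para to an ester is the retron of a nucleophilic aromatic substitution, and since the C2–O bond is not touched the configuration of C2 is carried through. The gain is the opening of ring B to an acyclic alcohol. The demand is sufficient activation of the fluoride and a base that does not isomerise the allylic ether.

**7 to 6.** The C2–O bond is exchanged for a C2–B bond. Oxidation of a secondary boronic ester is stereoretentive, and a secondary allylic boronate is what the key step delivers. The demand is an oxidant mild enough to spare the methyl ester and to avoid allylic transposition.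

**6 to 2, 3 and 4 (through 5).** The C3a–C3 and C2–C1' bonds are cut in one operation. The gain is three simple achiral pieces and a single stereocenter set by a catalyst. The demand is correct assignment of acceptor and migrating alkenyl groups in 5, a medium in which halide does not block palladium, and tolerance of the ester and the aryl fluoride of 2. Reagent 4 is a commercial Grignard solution; with NaOTf it avoids both a pyrophoric alkyllithium and a gaseous bromoalkene.

**2 to 1.** The O–S bond is cut. Commercial 1 has the hydroxyl, the fluoride and the ester in the required 3, 4 and 1 positions. The demand is only a clean O-sulfonylation, done with a crystalline triflimide and not with the fuming anhydride.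

## Other disconnections considered

**Alternative 1:** The cut is the C2–C3 bond of ring B. In the forward sense, A1 (N'-[(E)-{5-bromo-2-[(2R)-3-{[tert-butyl(dimethyl)silyl]oxy}-2-methylpropoxy]phenyl}methylidene]-4-methylbenzenesulfonohydrazide) would be turned by Cs2CO3 into its diazo form in the flask. [Co(3,5-DitBu-ChenPhyrin)] (divalent cobalt) would convert this into a cobalt-bound carbene radical at the future C3. The radical would abstract one hydrogen of the O–CH2 group through a six-membered transition state, and the C2 radical would then substitute at C3, closing ring B to give A2 ((2S)-5-bromo-2-[(2S)-1-{[tert-butyl(dimethyl)silyl]oxy}propan-2-yl]-2,3-dihydro-1-benzofuran).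

- In its favour: ring B and C2 arise in one catalytic step. C1' is bought with the side chain from the chiral pool, so its configuration would be beyond doubt; on this point the alternative is the better plan. The bromide at C5 of A2 could be taken to the propenoate by one Heck reaction, which is shorter than the three steps (6, 7 and 9) that the chosen plan spends on this group.
- Against it here: the hydrogen to be abstracted is activated only by oxygen, not by an aryl or vinyl group. The two O–CH2 hydrogens are diastereotopic next to C1', so catalyst and substrate control may oppose each other. Abstraction of the tertiary C1'–H through a seven-membered transition state would lead to a six-membered ring and erase C1'. The porphyrin ligand needs a multistep preparation, and a silyl ether must be put on and taken off.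
- Comparison: structurally, the alternative forms one C–C bond and ring B in its key step, while the chosen plan forms two C–C bonds and no ring. Mechanistically, it is radical hydrogen abstraction and rebound against a polar 1,2-metallate shift with a commercial ligand. In step count the two are expected to be about equal, because what is saved on the acrylate is spent on silyl handling and on freeing a Heck-derived propenoate ester beside the coumarate.

**Alternative 2:** The cut is the C1'–CH3 bond together with the C–O bond of the CH2OH group. In the forward sense, A3 ((2S)-5-bromo-2-ethenyl-2,3-dihydro-1-benzofuran) would react with Me3Al in the presence of (NMI)2ZrCl2 and methylaluminoxane, (MeAlO)n. Methyl would add to C1' and aluminium to the terminal carbon, and O2 would then oxidise the C–Al bond to give A4 ((2S)-2-[(2S)-5-bromo-2,3-dihydro-1-benzofuran-2-yl]propan-1-ol).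

- In its favour: C1' would be set by the chiral zirconocene and not by C2. If the bias exerted by C2 proves weak, this is the better way to control C1'. The primary alcohol appears in the same operation, which equals the chosen hydroboration in step count, and the bromide again allows a Heck reaction.
- Against it here: the vinyl group sits on a carbon that bears O1, and this ether oxygen can bind aluminium and zirconium next to the reacting alkene. α-Branched 1-alkenes are slow and less selective partners in this carbometalation. Inverse regiochemistry would place the metal β to O1 and open ring B by loss of aryloxide. Me3Al and methylaluminoxane are pyrophoric and the oxygenation of alkylalanes is hard to run safely, which runs against the safety aim. A3 must itself be made enantiopure by a further asymmetric step.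
- Comparison: structurally, the alternative makes the C1'–CH3 bond that the chosen plan brings in ready-made with 3. Mechanistically, it is carbometalation under catalyst control against hydrometalation under substrate control. In step economy there is no saving, and two catalyst-controlled events are needed where the chosen plan needs one.

**Alternative 3:** The cuts are the O1–C2 and C2–C1' bonds. In the forward sense, the appropriate enantiomer of Rh2(PTTL)4 (each rhodium divalent) would turn A5 (1-{5-bromo-2-[(2Z)-but-2-en-1-yloxy]phenyl}-2-diazoethan-1-one) into a carbenoid. The ether oxygen would capture it (O1–C2, closing the five-membered furanone ring), and the oxonium ylide would undergo a [2,3]-shift of the (Z)-crotyl group (C2–C1') to give A6 ((2R)-5-bromo-2-[(2S)-but-3-en-2-yl]-1-benzofuran-3(2H)-one).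

- In its favour: ring B, two bonds and both stereocenters would form in one step. In bonds and stereocenters per step the alternative is better than the chosen plan.
- Against it here: C2 of A6 lies between a ketone and an aryloxy group and is easily enolised, so its configuration is at risk in every step until the carbonyl is gone. Enantiocontrol requires the metal to stay bound to the ylide during the shift, and a free ylide would rearrange without induction. Removal of the C3 carbonyl and oxidative cleavage of the vinyl group to CH2OH add at least three redox steps. The diazoketone calls for diazomethane or a comparable diazo source.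
- Comparison: structurally, the key step is denser than that of the chosen plan. Mechanistically, it trades a configurationally stable boronate for a labile α-aryloxy ketone. In step economy the longer tail and the hazard of the diazo chemistry outweigh the dense key step, although the C5 handle is equal in value.

Key step: step 2

Remark on the chemistry: MandyPhos is 1,1'-bis[bis(4-methoxy-3,5-dimethylphenyl)phosphino]-2,2'-bis[α-(dimethylamino)benzyl]ferrocene; both antipodes are available, the route assumes the antipode that gives the S configuration at the boron-bearing carbon of 6, and this assignment is to be checked on alcohol 7 (MTPA esters) before material is carried forward.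

## Route

Step 1
Reactants: 1 methyl 4-fluoro-3-hydroxybenzoate
Product: 2 methyl 4-fluoro-3-{[(trifluoromethyl)sulfonyl]oxy}benzoate
Conditions: PhNTf2 (1.1 equiv), Et3N, DMAP (cat.), CH2Cl2, 0 °C → rt
Reagents that add atoms: N-phenylbis(trifluoromethanesulfonimide), O=S(=O)(N(c1ccccc1)S(=O)(=O)C(F)(F)F)C(F)(F)F
Why: O-Sulfonylation of an acidic phenol (ortho fluorine, meta ester) by triflyl transfer from the imide; the crystalline reagent replaces fuming Tf2O and its by-product is removed by a basic wash.

Step 2
Reactants: 3 4,4,5,5-tetramethyl-2-(prop-1-en-2-yl)-1,3,2-dioxaborolane; 4 vinylmagnesium bromide (commercial solution in THF); 2 methyl 4-fluoro-3-{[(trifluoromethyl)sulfonyl]oxy}benzoate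
Product: 6 methyl 4-fluoro-3-[(2S)-3-methyl-2-(4,4,5,5-tetramethyl-1,3,2-dioxaborolan-2-yl)but-3-en-1-yl]benzoate, via bromomagnesium vinyl(isopropenyl)pinacolborate 5 (not isolated)
Conditions: 3 (1.3 equiv), 4 (1.2 equiv), THF, 0 °C → rt; then NaOTf (2 equiv), Pd(OAc)2 (2 mol%), MandyPhos (2.4 mol%, antipode giving (S)-6), 2 (1.0 equiv), THF, 60 °C
Reagents that add atoms: none
Why: Addition of 4 to 3 gives the four-coordinate borate 5; NaOTf exchanges the counter-ion and takes the bromide out of play, so that commercial 4 can replace a vinyllithium made by bromine–lithium exchange, which would need a pyrophoric alkyllithium and a gaseous bromoalkene and would bring lithium bromide, an inhibitor of the cationic pathway. Zerovalent palladium, formed from Pd(OAc)2 and the bisphosphine, inserts into the C–OTf bond of 2 to give a cationic arylpalladium species (divalent palladium) that binds the unsubstituted vinyl group of 5. The isopropenyl group then shifts from boron to the boron-bearing carbon on the face opposite to palladium (C2–C1' bond), and C–C reductive elimination from the alkyl(aryl)palladium intermediate forms the C3a–C3 bond and returns zerovalent palladium. The closest known reaction type is the enantioselective conjunctive cross-coupling of bis(alkenyl)borates with aryl triflates to α-chiral allylic boronic esters, including its variant with Grignard-derived borates and NaOTf. No ring is closed in this step. The one new stereocenter, C2, is controlled by the chiral bisphosphine on palladium, which decides at which face of the bound vinyl group the 1,2-shift takes place. The step needs vinyl as acceptor and isopropenyl as migrating group, secured by the easier π-binding of the unsubstituted alkene, and it needs the 1,2-shift to beat direct alkenyl transfer to palladium and β-hydride elimination, secured by the triflate-derived cationic palladium and the wide-bite-angle ligand. The ester and the aryl fluoride are inert to 5, the slight excess of 3 over 4 leaves no free Grignard reagent for the ester, and an ester and not an aldehyde is carried because the allylboronate 6 would add to a formyl group.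

Step 3
Reactants: 6 methyl 4-fluoro-3-[(2S)-3-methyl-2-(4,4,5,5-tetramethyl-1,3,2-dioxaborolan-2-yl)but-3-en-1-yl]benzoate
Product: 7 methyl 4-fluoro-3-[(2S)-2-hydroxy-3-methylbut-3-en-1-yl]benzoate
Conditions: NaBO3·4H2O (3 equiv), THF/H2O (1:1), rt
Reagents that add atoms: sodium perborate (used as NaBO3·4H2O), [Na+].[Na+].O[B-]1(O)OO[B-](O)(O)OO1
Why: Oxidation of the C–B bond by 1,2-shift of C2 from boron to peroxide oxygen, which proceeds with retention and without allylic transposition; the nearly neutral perborate spares the methyl ester that NaOH/H2O2 would saponify.

Step 4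
Reactants: 7 methyl 4-fluoro-3-[(2S)-2-hydroxy-3-methylbut-3-en-1-yl]benzoate
Product: 8 methyl (2S)-2-(prop-1-en-2-yl)-2,3-dihydro-1-benzofuran-5-carboxylate
Conditions: t-BuOK (1.2 equiv), THF, 0 → 50 °C
Reagents that add atoms: none
Why: Intramolecular nucleophilic aromatic substitution: the alkoxide adds to the fluorine-bearing carbon para to the ester, the ester stabilises the anionic adduct, and loss of fluoride closes ring B (O1–C7a) in the 5-exo-trig mode; the C2–O bond is not touched, so C2 keeps its configuration, and THF is used instead of DMSO to avoid base-induced isomerisation of the allylic ether.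

Step 5
Reactants: 8 methyl (2S)-2-(prop-1-en-2-yl)-2,3-dihydro-1-benzofuran-5-carboxylate
Product: 10 methyl (2S)-2-[(2S)-1-hydroxypropan-2-yl]-2,3-dihydro-1-benzofuran-5-carboxylate, via catechol boronate 9 (not isolated)
Conditions: catecholborane (2 equiv), Rh(PPh3)3Cl (3 mol%), THF, 20 °C; then NaBO3·4H2O, THF/H2O, rt
Reagents that add atoms: catecholborane, B1Oc2ccccc2O1 (boron and catechol of 9); sodium perborate (used as NaBO3·4H2O), [Na+].[Na+].O[B-]1(O)OO[B-](O)(O)OO1 (hydroxyl oxygen of 10)
Why: Rhodium-catalysed hydroboration (B–H addition to monovalent rhodium, alkene insertion placing the metal on the terminal carbon, C–B reductive elimination) gives the anti-Markovnikov boronate, and oxidation with retention gives the primary alcohol. C1' is set by the C2 stereocenter: the metal hydride should take the alkene face anti to the allylic C2–O1 bond in the conformer with C2–H near the alkene plane, which is the syn-selective course known for 1,1-disubstituted alkenes with an allylic oxygen and corresponds to (2S,1'S).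

Step 6
Reactants: 10 methyl (2S)-2-[(2S)-1-hydroxypropan-2-yl]-2,3-dihydro-1-benzofuran-5-carboxylate
Product: 11 (2S)-2-[(2S)-5-(hydroxymethyl)-2,3-dihydro-1-benzofuran-2-yl]propan-1-ol
Conditions: LiAlH4 (THF solution), THF, 0 °C; aqueous potassium sodium tartrate work-up
Reagents that add atoms: none
Why: Hydride reduction of the aryl ester to the benzylic alcohol; no stereocenter is involved, and the neutral work-up protects the acid-sensitive 4-alkoxybenzyl alcohol.

Step 7
Reactants: 11 (2S)-2-[(2S)-5-(hydroxymethyl)-2,3-dihydro-1-benzofuran-2-yl]propan-1-ol
Product: 12 (2S)-2-[(2S)-1-hydroxypropan-2-yl]-2,3-dihydro-1-benzofuran-5-carbaldehyde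
Conditions: activated MnO2 (10 equiv), CH2Cl2, rt
Reagents that add atoms: none
Why: Chemoselective oxidation of the benzylic alcohol on the MnO2 surface; the saturated primary alcohol is not oxidised under these conditions, so no protecting group is needed.

Step 8
Reactants: 12 (2S)-2-[(2S)-1-hydroxypropan-2-yl]-2,3-dihydro-1-benzofuran-5-carbaldehyde; 13 (2E)-3-(4-hydroxyphenyl)prop-2-enoic acid
Product: 14 (2S)-2-[(2S)-5-formyl-2,3-dihydro-1-benzofuran-2-yl]propyl (2E)-3-(4-hydroxyphenyl)prop-2-enoate
Conditions: 13 (1.3 equiv), PPh3 (1.5 equiv), DIAD (1.5 equiv, slow addition), THF, 0 °C → rt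
Reagents that add atoms: none
Why: Mitsunobu esterification: the carboxylic acid, far more acidic than the phenol, protonates the phosphine–azodicarboxylate adduct, and the carboxylate displaces the alkoxyphosphonium group at the primary carbon, so the phenolic acid is used unprotected. The reacting carbon is not a stereocenter and C1' is untouched.

Step 9
Reactants: 14 (2S)-2-[(2S)-5-formyl-2,3-dihydro-1-benzofuran-2-yl]propyl (2E)-3-(4-hydroxyphenyl)prop-2-enoate; 15 malonic acid (propanedioic acid)
Product: 16 (2E)-3-[(2S)-2-{(2S)-1-[(2E)-3-(4-hydroxyphenyl)prop-2-enoyloxy]propan-2-yl}-2,3-dihydro-1-benzofuran-5-yl]prop-2-enoic acid (CNP0224846.1)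
Conditions: 15 (3 equiv), pyridine, piperidine (0.1 equiv), 80 °C; then cold dilute HCl
Reagents that add atoms: none
Why: Knoevenagel–Doebner condensation: iminium-activated aldehyde and malonate give the arylidene malonic acid, which loses CO2 in warm pyridine to the (E)-propenoic acid. The acid is released free, the alkyl coumarate and the phenol are not attacked by catalytic amine, and neither stereocenter is acidic.

## Compound list

1 | methyl 4-fluoro-3-hydroxybenzoate | COC(=O)c1ccc(F)c(O)c1 | starting material
2 | methyl 4-fluoro-3-{[(trifluoromethyl)sulfonyl]oxy}benzoate | COC(=O)c1ccc(F)c(OS(=O)(=O)C(F)(F)F)c1 | intermediate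
3 | 4,4,5,5-tetramethyl-2-(prop-1-en-2-yl)-1,3,2-dioxaborolane | CC(=C)B1OC(C)(C)C(C)(C)O1 | starting material
4 | vinylmagnesium bromide | C=C[Mg]Br | starting material
5 | bromomagnesium 2-ethenyl-4,4,5,5-tetramethyl-2-(prop-1-en-2-yl)-1,3,2-dioxaborolan-2-uide | C=C[B-]1(C(C)=C)OC(C)(C)C(C)(C)O1.[Mg+]Br | intermediate
6 | methyl 4-fluoro-3-[(2S)-3-methyl-2-(4,4,5,5-tetramethyl-1,3,2-dioxaborolan-2-yl)but-3-en-1-yl]benzoate | C=C(C)[C@@H](B1OC(C)(C)C(C)(C)O1)Cc1cc(C(=O)OC)ccc1F | intermediate
7 | methyl 4-fluoro-3-[(2S)-2-hydroxy-3-methylbut-3-en-1-yl]benzoate | C=C(C)[C@@H](O)Cc1cc(C(=O)OC)ccc1F | intermediate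
8 | methyl (2S)-2-(prop-1-en-2-yl)-2,3-dihydro-1-benzofuran-5-carboxylate | C=C(C)[C@@H]1Cc2cc(C(=O)OC)ccc2O1 | intermediate
9 | methyl (2S)-2-[(2S)-1-(1,3,2-benzodioxaborol-2-yl)propan-2-yl]-2,3-dihydro-1-benzofuran-5-carboxylate | C[C@@H](CB1Oc2ccccc2O1)[C@@H]1Cc2cc(C(=O)OC)ccc2O1 | intermediate
10 | methyl (2S)-2-[(2S)-1-hydroxypropan-2-yl]-2,3-dihydro-1-benzofuran-5-carboxylate | C[C@@H](CO)[C@@H]1Cc2cc(C(=O)OC)ccc2O1 | intermediate
11 | (2S)-2-[(2S)-5-(hydroxymethyl)-2,3-dihydro-1-benzofuran-2-yl]propan-1-ol | C[C@@H](CO)[C@@H]1Cc2cc(CO)ccc2O1 | intermediate
12 | (2S)-2-[(2S)-1-hydroxypropan-2-yl]-2,3-dihydro-1-benzofuran-5-carbaldehyde | C[C@@H](CO)[C@@H]1Cc2cc(C=O)ccc2O1 | intermediate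
13 | (2E)-3-(4-hydroxyphenyl)prop-2-enoic acid | O=C(O)/C=C/c1ccc(O)cc1 | starting material
14 | (2S)-2-[(2S)-5-formyl-2,3-dihydro-1-benzofuran-2-yl]propyl (2E)-3-(4-hydroxyphenyl)prop-2-enoate | C[C@@H](COC(=O)/C=C/c1ccc(O)cc1)[C@@H]1Cc2cc(C=O)ccc2O1 | intermediate
15 | malonic acid | O=C(O)CC(=O)O | starting material
16 | (2E)-3-[(2S)-2-{(2S)-1-[(2E)-3-(4-hydroxyphenyl)prop-2-enoyloxy]propan-2-yl}-2,3-dihydro-1-benzofuran-5-yl]prop-2-enoic acid | C[C@@H](COC(=O)/C=C/c1ccc(O)cc1)[C@@H]1Cc2cc(/C=C/C(=O)O)ccc2O1 | target

## Step count and least certain steps

Total step count: 9. Longest linear sequence: 9 steps (1 to 16).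

**Step 2 (key step).** Direct transfer of an alkenyl group from boron to palladium (Suzuki-type coupling) may compete with the 1,2-shift. Residual bromide may slow the catalyst. Facial discrimination may be lower than usual because the arylpalladium species carries an ortho fluorine. The fallback sets out from 2 and returns at 7, and sets C2 by epoxidation instead of by the coupling.
- A linear-selective Suzuki–Miyaura coupling of 2 with 3-methylbut-2-en-1-ylboronic acid pinacol ester (Pd(OAc)2, bulky biarylphosphine, K3PO4, THF/H2O) should give methyl 4-fluoro-3-(3-methylbut-2-en-1-yl)benzoate F1.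
- Shi epoxidation of the trisubstituted alkene (antipode of the fructose-derived ketone expected to give the S epoxide, KHSO5, K2CO3 buffer, MeCN/dimethoxymethane/H2O, 0 °C) should give methyl 3-{[(2S)-3,3-dimethyloxiran-2-yl]methyl}-4-fluorobenzoate F2.
- TMSOTf and DBU (toluene, −78 °C → rt) should open the epoxide at the tertiary carbon and remove a methyl proton to give methyl 4-fluoro-3-{(2S)-3-methyl-2-[(trimethylsilyl)oxy]but-3-en-1-yl}benzoate F3. Citric acid in MeOH then frees 7.
- The C2–O bond is never broken, so the configuration of the epoxide is carried into 7.

**Step 5.** Facial selectivity may be poor, because O1 is tied back in ring B and is smaller than the silyloxy groups for which the syn preference of the catalysed reaction is best established. Uncatalysed hydroboration by borane formed from decomposing catecholborane would favour the anti isomer. The fallback sets out from 7 and returns at 10, and sets C1' on the acyclic silyl ether before ring closure.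
- TBSCl and imidazole in DMF should give methyl 3-[(2S)-2-{[tert-butyl(dimethyl)silyl]oxy}-3-methylbut-3-en-1-yl]-4-fluorobenzoate F4.
- Catecholborane with Rh(PPh3)3Cl in THF should give methyl 3-[(2S,3S)-4-(1,3,2-benzodioxaborol-2-yl)-2-{[tert-butyl(dimethyl)silyl]oxy}-3-methylbutyl]-4-fluorobenzoate F5, which NaBO3·4H2O oxidises to methyl 3-[(2S,3S)-2-{[tert-butyl(dimethyl)silyl]oxy}-4-hydroxy-3-methylbutyl]-4-fluorobenzoate F6.
- Bu4NF in THF should give methyl 3-[(2S,3S)-2,4-dihydroxy-3-methylbutyl]-4-fluorobenzoate F7.
- t-BuOK in THF should close ring B through the secondary alkoxide and give 10; five-membered closure is expected to outrun seven-membered closure through the primary alkoxide.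

**Step 8.** O-Alkylation of the phenol may compete, and displacement at the β-branched primary carbon may be slow enough for the activated alcohol to be diverted to hydrazide by-products. The fallback sets out from 12 and 13 and returns at 14, and uses acyl activation with a protected phenol.
- Treatment of 13 with TBSCl (2.2 equiv) and imidazole in DMF should give tert-butyl(dimethyl)silyl (2E)-3-(4-{[tert-butyl(dimethyl)silyl]oxy}phenyl)prop-2-enoate F8. Its silyl ester is cleaved on work-up with AcOH in THF/H2O to give (2E)-3-(4-{[tert-butyl(dimethyl)silyl]oxy}phenyl)prop-2-enoic acid F9.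
- Steglich esterification of 12 with F9 (EDC·HCl, DMAP, CH2Cl2, rt) should give (2S)-2-[(2S)-5-formyl-2,3-dihydro-1-benzofuran-2-yl]propyl (2E)-3-(4-{[tert-butyl(dimethyl)silyl]oxy}phenyl)prop-2-enoate F10.
- Bu4NF buffered with AcOH (THF, 0 °C) removes the aryl silyl ether and gives 14.

**Step 9.** Piperidine may add to or cleave the coumarate ester, and decarboxylation may be incomplete at a temperature the ester tolerates. The fallback sets out from 14 and returns at 16, and uses olefination followed by acidolysis.
- Wittig reaction of 14 with tert-butyl (triphenylphosphoranylidene)acetate (2 equiv, toluene, 40 °C) should give tert-butyl (2E)-3-[(2S)-2-{(2S)-1-[(2E)-3-(4-hydroxyphenyl)prop-2-enoyloxy]propan-2-yl}-2,3-dihydro-1-benzofuran-5-yl]prop-2-enoate F11.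
- CF3CO2H in CH2Cl2 (0 °C) cleaves the tert-butyl ester without touching the alkyl coumarate and gives 16.

## Further compounds

F1 | step 2 | methyl 4-fluoro-3-(3-methylbut-2-en-1-yl)benzoate | COC(=O)c1ccc(F)c(CC=C(C)C)c1
F2 | step 2 | methyl 3-{[(2S)-3,3-dimethyloxiran-2-yl]methyl}-4-fluorobenzoate | CC1(C)O[C@H]1Cc1cc(C(=O)OC)ccc1F
F3 | step 2 | methyl 4-fluoro-3-{(2S)-3-methyl-2-[(trimethylsilyl)oxy]but-3-en-1-yl}benzoate | C=C(C)[C@@H](O[Si](C)(C)C)Cc1cc(C(=O)OC)ccc1F
F4 | step 5 | methyl 3-[(2S)-2-{[tert-butyl(dimethyl)silyl]oxy}-3-methylbut-3-en-1-yl]-4-fluorobenzoate | C=C(C)[C@@H](O[Si](C)(C)C(C)(C)C)Cc1cc(C(=O)OC)ccc1F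
F5 | step 5 | methyl 3-[(2S,3S)-4-(1,3,2-benzodioxaborol-2-yl)-2-{[tert-butyl(dimethyl)silyl]oxy}-3-methylbutyl]-4-fluorobenzoate | C[C@@H](CB1Oc2ccccc2O1)[C@@H](O[Si](C)(C)C(C)(C)C)Cc1cc(C(=O)OC)ccc1F
F6 | step 5 | methyl 3-[(2S,3S)-2-{[tert-butyl(dimethyl)silyl]oxy}-4-hydroxy-3-methylbutyl]-4-fluorobenzoate | C[C@@H](CO)[C@@H](O[Si](C)(C)C(C)(C)C)Cc1cc(C(=O)OC)ccc1F
F7 | step 5 | methyl 3-[(2S,3S)-2,4-dihydroxy-3-methylbutyl]-4-fluorobenzoate | C[C@@H](CO)[C@@H](O)Cc1cc(C(=O)OC)ccc1F
F8 | step 8 | tert-butyl(dimethyl)silyl (2E)-3-(4-{[tert-butyl(dimethyl)silyl]oxy}phenyl)prop-2-enoate | CC(C)(C)[Si](C)(C)OC(=O)/C=C/c1ccc(O[Si](C)(C)C(C)(C)C)cc1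
F9 | step 8 | (2E)-3-(4-{[tert-butyl(dimethyl)silyl]oxy}phenyl)prop-2-enoic acid | CC(C)(C)[Si](C)(C)Oc1ccc(/C=C/C(=O)O)cc1
F10 | step 8 | (2S)-2-[(2S)-5-formyl-2,3-dihydro-1-benzofuran-2-yl]propyl (2E)-3-(4-{[tert-butyl(dimethyl)silyl]oxy}phenyl)prop-2-enoate | C[C@@H](COC(=O)/C=C/c1ccc(O[Si](C)(C)C(C)(C)C)cc1)[C@@H]1Cc2cc(C=O)ccc2O1
F11 | step 9 | tert-butyl (2E)-3-[(2S)-2-{(2S)-1-[(2E)-3-(4-hydroxyphenyl)prop-2-enoyloxy]propan-2-yl}-2,3-dihydro-1-benzofuran-5-yl]prop-2-enoate | C[C@@H](COC(=O)/C=C/c1ccc(O)cc1)[C@@H]1Cc2cc(/C=C/C(=O)OC(C)(C)C)ccc2O1
A1 | alternative 1 | N'-[(E)-{5-bromo-2-[(2R)-3-{[tert-butyl(dimethyl)silyl]oxy}-2-methylpropoxy]phenyl}methylidene]-4-methylbenzenesulfonohydrazide | C[C@@H](CO[Si](C)(C)C(C)(C)C)COc1ccc(Br)cc1/C=N/NS(=O)(=O)c1ccc(C)cc1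
A2 | alternative 1 | (2S)-5-bromo-2-[(2S)-1-{[tert-butyl(dimethyl)silyl]oxy}propan-2-yl]-2,3-dihydro-1-benzofuran | C[C@@H](CO[Si](C)(C)C(C)(C)C)[C@@H]1Cc2cc(Br)ccc2O1
A3 | alternative 2 | (2S)-5-bromo-2-ethenyl-2,3-dihydro-1-benzofuran | C=C[C@@H]1Cc2cc(Br)ccc2O1
A4 | alternative 2 | (2S)-2-[(2S)-5-bromo-2,3-dihydro-1-benzofuran-2-yl]propan-1-ol | C[C@@H](CO)[C@@H]1Cc2cc(Br)ccc2O1
A5 | alternative 3 | 1-{5-bromo-2-[(2Z)-but-2-en-1-yloxy]phenyl}-2-diazoethan-1-one | C/C=C\COc1ccc(Br)cc1C(=O)C=[N+]=[N-]
A6 | alternative 3 | (2R)-5-bromo-2-[(2S)-but-3-en-2-yl]-1-benzofuran-3(2H)-one | C[C@@H](C=C)[C@@H]1C(=O)c2cc(Br)ccc2O1
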